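**Plan**
Cuts, in retrosynthetic order: (i) the aryl–vinyl bond between C4 of the dihydrobenzofuran and the β-carbon of the acrylate; (ii) the acrylate O–acyl bond to methyl (R)-danshensu; (iii) in the benzofuran half, the C2–C3 bond and the two catechol O–CH2 bonds of an arylacetate.
Forward: the dihydrofuran ring arises first, by Rh(II)-carbenoid 1,5-C–H insertion of a diazo arylacetate into its ortho O-benzyl ether; benzyl groups are then exchanged for TIPS, the side chain is joined by Pd(II) C–H olefination, and fluoride frees the five phenols.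
Enabling feature: the free carboxylic acid on C3 of the dihydrofuran ring, one sp3 carbon from C3a of the benzo ring. As carboxylate it carries Pd(II) through a six-membered palladacycle to C4–H, the only C–H ortho to C3a (the other ortho atom, C7a, bears the ring oxygen); the target keeps exactly this acid free, so no halogen or auxiliary is needed.
Stereochemistry: C2 (S) from the chiral Rh(II) catalyst; C3 (S) by base equilibration to the trans ester; the side-chain centre (R) from natural sodium danshensu; the E-alkene from syn β-hydride elimination.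

Key step: step 11

Assumption: the R-configured catalyst Rh2(R-PTTL)4 is taken, by analogy with the accepted model for phthalimido-amino-acid Rh(II) carboxylates, as the antipode that leads to 2S in step 4; if the sense were opposite, the S-catalyst would be used and nothing else would change.

**Route**

Step 1
Reactants: 1 2-(2,3-dimethoxyphenyl)acetic acid
Product: 3 methyl 2-(2,3-dihydroxyphenyl)acetate, via dihydroxy acid 2 (not isolated)
Conditions: BBr3 (3.5 equiv), CH2Cl2, −78 °C to rt; then MeOH, 0 °C to reflux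
Reagents that add atoms: methanol (CO)
Why: Boron tribromide cleaves both aryl methyl ethers (Lewis-acid O-demethylation), and the methanol quench generates HBr in methanol, which esterifies the liberated acid (Fischer esterification) so that the catechol should emerge as the open methyl ester and not as the lactone.

Step 2
Reactants: 3 methyl 2-(2,3-dihydroxyphenyl)acetate; 4 3,4-bis(benzyloxy)benzyl chloride (2.3 equiv)
Product: 5 methyl 2-(2,3-bis{[3,4-bis(benzyloxy)benzyl]oxy}phenyl)acetate
Conditions: K2CO3, KI (cat.), DMF, 60 °C, argon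
Reagents that add atoms: none
Why: Williamson etherification of both phenoxides with the activated benzylic chloride installs in one operation the ortho ether whose O–CH2 becomes C2 and, on the neighbouring oxygen, a hydrogenolysable protecting group, so the two catechol oxygens need not be differentiated, and the meta-placed ether cannot reach the later carbene for geometric reasons.

Step 3
Reactants: 5 methyl 2-(2,3-bis{[3,4-bis(benzyloxy)benzyl]oxy}phenyl)acetate
Product: 6 methyl 2-(2,3-bis{[3,4-bis(benzyloxy)benzyl]oxy}phenyl)-2-diazoacetate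
Conditions: p-ABSA (1.3 equiv), DBU, MeCN, 0 °C to rt
Reagents that add atoms: 4-acetamidobenzenesulfonyl azide, p-ABSA (CC(=O)Nc1ccc(cc1)S(=O)(=O)N=[N+]=[N-])
Why: Regitz diazo transfer from the sulfonyl azide to the DBU-generated enolate of an arylacetate is the standard entry to aryl diazoacetates and tolerates benzyl ethers.

Step 4
Reactants: 6 methyl 2-(2,3-bis{[3,4-bis(benzyloxy)benzyl]oxy}phenyl)-2-diazoacetate
Product: 7 methyl (2S,3R)-2-[3,4-bis(benzyloxy)phenyl]-7-{[3,4-bis(benzyloxy)benzyl]oxy}-2,3-dihydro-1-benzofuran-3-carboxylate (cis)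
Conditions: Rh2(R-PTTL)4 (1 mol%), toluene, −60 °C
Reagents that add atoms: none
Why: Rh(II)-carbenoid intramolecular 1,5-C–H insertion of the donor/acceptor carbene into the ether O–CH2 bond, activated by oxygen and by the electron-rich aryl group, closes the dihydrofuran ring at C2–C3, with the chiral phthalimido-tert-leucinate catalyst selecting one enantiotopic benzylic hydrogen to set C2 as S and the concerted insertion giving the kinetic cis ester (3R).

Step 5
Reactants: 7 methyl (2S,3R)-2-[3,4-bis(benzyloxy)phenyl]-7-{[3,4-bis(benzyloxy)benzyl]oxy}-2,3-dihydro-1-benzofuran-3-carboxylate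
Product: 9 (2S,3S)-2-[3,4-bis(benzyloxy)phenyl]-7-{[3,4-bis(benzyloxy)benzyl]oxy}-2,3-dihydro-1-benzofuran-3-carboxylic acid, via trans methyl ester 8 (not isolated)
Conditions: NaOMe (0.3 equiv), MeOH/THF, rt; then LiOH (3 equiv), H2O, rt; aq. HCl work-up
Reagents that add atoms: lithium hydroxide, aqueous ([Li+].[OH-])
Why: Methoxide reversibly enolises the ester and equilibrates C3 to the thermodynamically preferred trans arrangement (3S) without touching C2, after which saponification of the methyl ester gives the acid, an epimerisation–hydrolysis sequence well established for 2-aryl-2,3-dihydrobenzofuran-3-carboxylates.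

Step 6
Reactants: 9 (2S,3S)-2-[3,4-bis(benzyloxy)phenyl]-7-{[3,4-bis(benzyloxy)benzyl]oxy}-2,3-dihydro-1-benzofuran-3-carboxylic acid
Product: 10 (2S,3S)-2-(3,4-dihydroxyphenyl)-7-hydroxy-2,3-dihydro-1-benzofuran-3-carboxylic acid
Conditions: H2 (1 atm), 10% Pd/C, THF/MeOH, rt
Reagents that add atoms: none
Why: Heterogeneous hydrogenolysis should cleave the four benzyl ethers and the acyclic dioxygenated benzyl ether at O7 much faster than the ring C2–O1 bond, which, as in phenylcoumaran lignans, is expected to survive Pd/C under one atmosphere of hydrogen at room temperature.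

Step 7
Reactants: 10 (2S,3S)-2-(3,4-dihydroxyphenyl)-7-hydroxy-2,3-dihydro-1-benzofuran-3-carboxylic acid
Product: 12 (2S,3S)-2-[3,4-bis(triisopropylsilyloxy)phenyl]-7-(triisopropylsilyloxy)-2,3-dihydro-1-benzofuran-3-carboxylic acid, via silyl ester 11 (not isolated)
Conditions: TIPSCl (5 equiv), imidazole (10 equiv), DMF, rt; then K2CO3 (1.2 equiv), THF/MeOH/H2O, 0 °C; dilute aq. HCl work-up
Reagents that add atoms: chlorotriisopropylsilane, TIPSCl (CC(C)[Si](Cl)(C(C)C)C(C)C)
Why: Silylation of the three phenols and the acid, followed by selective carbonate-mediated cleavage of the far more labile silyl ester, should leave the free acid needed as directing group together with base-robust, fluoride-labile aryl TIPS ethers.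

Step 8
Reactants: 13 sodium (2R)-3-(3,4-dihydroxyphenyl)-2-hydroxypropanoate (sodium danshensu)
Product: 14 methyl (2R)-3-(3,4-dihydroxyphenyl)-2-hydroxypropanoate
Conditions: HCl (1.25 M in MeOH, 3 equiv), rt
Reagents that add atoms: methanol (CO)
Why: Fischer esterification of the chiral-pool hydroxy acid in methanolic HCl does not involve the stereocentre, so the R configuration of natural danshensu is carried over unchanged.

Step 9
Reactants: 14 methyl (2R)-3-(3,4-dihydroxyphenyl)-2-hydroxypropanoate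
Product: 15 methyl (2R)-3-[3,4-bis(triisopropylsilyloxy)phenyl]-2-hydroxypropanoate
Conditions: TIPSCl (2.2 equiv), imidazole (5 equiv), DMF, 0 °C to rt
Reagents that add atoms: chlorotriisopropylsilane, TIPSCl (CC(C)[Si](Cl)(C(C)C)C(C)C)
Why: Chemoselective silylation, in which the acidic phenols react with TIPSCl/imidazole far faster than the secondary alcohol next to the ester, for which the bulky silyl chloride is a poor electrophile.

Step 10
Reactants: 15 methyl (2R)-3-[3,4-bis(triisopropylsilyloxy)phenyl]-2-hydroxypropanoate; 16 acryloyl chloride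
Product: 17 methyl (2R)-2-(acryloyloxy)-3-[3,4-bis(triisopropylsilyloxy)phenyl]propanoate
Conditions: Et3N, DMAP (cat.), CH2Cl2, −20 to 0 °C
Reagents that add atoms: none
Why: Acylation of the secondary alcohol with an acid chloride and a tertiary amine at low temperature is a standard esterification that leaves the α-stereocentre untouched because its C–O bond is not broken.

Step 11
Reactants: 12 (2S,3S)-2-[3,4-bis(triisopropylsilyloxy)phenyl]-7-(triisopropylsilyloxy)-2,3-dihydro-1-benzofuran-3-carboxylic acid; 17 methyl (2R)-2-(acryloyloxy)-3-[3,4-bis(triisopropylsilyloxy)phenyl]propanoate (1.3 equiv)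
Product: 18 (2S,3S)-2-[3,4-bis(triisopropylsilyloxy)phenyl]-4-[(E)-3-({(2R)-3-[3,4-bis(triisopropylsilyloxy)phenyl]-1-methoxy-1-oxopropan-2-yl}oxy)-3-oxoprop-1-en-1-yl]-7-(triisopropylsilyloxy)-2,3-dihydro-1-benzofuran-3-carboxylic acid
Conditions: Pd(OAc)2 (10 mol%), Ac-Ile-OH (20 mol%), KHCO3 (2 equiv), O2 (1 atm), t-AmOH, 85 °C; dilute aq. HCl work-up
Reagents that add atoms: none
Why: The potassium carboxylate of 12 binds Pd(II) through oxygen, the N-acetyl-isoleucine ligand acts as internal base in a concerted metalation–deprotonation of C4–H to give a six-membered palladacycle (Pd–O–C(=O)–C3–C3a–C4), acrylate 17 coordinates and inserts with the aryl group going to the terminal CH2, syn β-hydride elimination releases the cinnamate, and O2 reoxidises Pd(0). The closest known reaction type is the carboxylate-directed, amino-acid-ligand-accelerated Pd(II) ortho-C–H olefination of phenylacetic acids with acrylates (Fujiwara–Moritani, oxidative Heck). No ring of the product is closed; the only ring formed is the transient six-membered palladacycle, made by cyclometalation through the carboxylate oxygen. No stereocentre is created; the E geometry follows from syn insertion and syn β-hydride elimination with aryl and ester anti. Site selectivity among the six aromatic C–H bonds of 12 is required and is secured because C4–H is the only C–H ortho to C3a (C7a carries the ring oxygen) while the C–H bonds of the C2 aryl group would need a seven-membered palladacycle, so mono-olefination is automatic. C3 must not epimerise and the silyl ethers must survive: the substrate reacts as a carboxylate that bicarbonate cannot enolise, trans is in any case the thermodynamic arrangement, and TIPS was chosen for its resistance to bicarbonate in tert-amyl alcohol at 85 °C.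

Step 12
Reactants: 18 (2S,3S)-2-[3,4-bis(triisopropylsilyloxy)phenyl]-4-[(E)-3-({(2R)-3-[3,4-bis(triisopropylsilyloxy)phenyl]-1-methoxy-1-oxopropan-2-yl}oxy)-3-oxoprop-1-en-1-yl]-7-(triisopropylsilyloxy)-2,3-dihydro-1-benzofuran-3-carboxylic acid
Product: 19 (2S,3S)-2-(3,4-dihydroxyphenyl)-4-[(E)-3-{[(2R)-3-(3,4-dihydroxyphenyl)-1-methoxy-1-oxopropan-2-yl]oxy}-3-oxoprop-1-en-1-yl]-7-hydroxy-2,3-dihydro-1-benzofuran-3-carboxylic acid (CNP0120702.1)
Conditions: TBAF/AcOH (1:1, 6 equiv), THF, 0 °C to rt, argon; acidic work-up, reversed-phase purification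
Reagents that add atoms: none
Why: Fluoride cleaves the five aryl silyl ethers at silicon, and buffering with acetic acid keeps the medium non-basic so that the methyl ester, the enoate ester, the C3 stereocentre and the oxidation-prone catechols should be unaffected.

**Compound list**
1 | 2-(2,3-dimethoxyphenyl)acetic acid | COc1cccc(CC(=O)O)c1OC | starting material
2 | 2-(2,3-dihydroxyphenyl)acetic acid | OC(=O)Cc1cccc(O)c1O | intermediate
3 | methyl 2-(2,3-dihydroxyphenyl)acetate | COC(=O)Cc1cccc(O)c1O | intermediate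
4 | 3,4-bis(benzyloxy)benzyl chloride | ClCc1ccc(OCc2ccccc2)c(OCc2ccccc2)c1 | starting material
5 | methyl 2-(2,3-bis{[3,4-bis(benzyloxy)benzyl]oxy}phenyl)acetate | COC(=O)Cc1cccc(OCc2ccc(OCc3ccccc3)c(OCc3ccccc3)c2)c1OCc1ccc(OCc2ccccc2)c(OCc2ccccc2)c1 | intermediate
6 | methyl 2-(2,3-bis{[3,4-bis(benzyloxy)benzyl]oxy}phenyl)-2-diazoacetate | COC(=O)C(=[N+]=[N-])c1cccc(OCc2ccc(OCc3ccccc3)c(OCc3ccccc3)c2)c1OCc1ccc(OCc2ccccc2)c(OCc2ccccc2)c1 | intermediate
7 | methyl (2S,3R)-2-[3,4-bis(benzyloxy)phenyl]-7-{[3,4-bis(benzyloxy)benzyl]oxy}-2,3-dihydro-1-benzofuran-3-carboxylate (cis) | c1ccc(OCc3ccc(OCc4ccccc4)c(OCc4ccccc4)c3)c2c1[C@@H](C(=O)OC)[C@@H](c1ccc(OCc3ccccc3)c(OCc3ccccc3)c1)O2 | intermediate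
8 | methyl (2S,3S)-2-[3,4-bis(benzyloxy)phenyl]-7-{[3,4-bis(benzyloxy)benzyl]oxy}-2,3-dihydro-1-benzofuran-3-carboxylate (trans) | c1ccc(OCc3ccc(OCc4ccccc4)c(OCc4ccccc4)c3)c2c1[C@H](C(=O)OC)[C@@H](c1ccc(OCc3ccccc3)c(OCc3ccccc3)c1)O2 | intermediate
9 | (2S,3S)-2-[3,4-bis(benzyloxy)phenyl]-7-{[3,4-bis(benzyloxy)benzyl]oxy}-2,3-dihydro-1-benzofuran-3-carboxylic acid | c1ccc(OCc3ccc(OCc4ccccc4)c(OCc4ccccc4)c3)c2c1[C@H](C(=O)O)[C@@H](c1ccc(OCc3ccccc3)c(OCc3ccccc3)c1)O2 | intermediate
10 | (2S,3S)-2-(3,4-dihydroxyphenyl)-7-hydroxy-2,3-dihydro-1-benzofuran-3-carboxylic acid | c1ccc(O)c2c1[C@H](C(=O)O)[C@@H](c1ccc(O)c(O)c1)O2 | intermediate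
11 | triisopropylsilyl (2S,3S)-2-[3,4-bis(triisopropylsilyloxy)phenyl]-7-(triisopropylsilyloxy)-2,3-dihydro-1-benzofuran-3-carboxylate | c1ccc(O[Si](C(C)C)(C(C)C)C(C)C)c2c1[C@H](C(=O)O[Si](C(C)C)(C(C)C)C(C)C)[C@@H](c1ccc(O[Si](C(C)C)(C(C)C)C(C)C)c(O[Si](C(C)C)(C(C)C)C(C)C)c1)O2 | intermediate
12 | (2S,3S)-2-[3,4-bis(triisopropylsilyloxy)phenyl]-7-(triisopropylsilyloxy)-2,3-dihydro-1-benzofuran-3-carboxylic acid | c1ccc(O[Si](C(C)C)(C(C)C)C(C)C)c2c1[C@H](C(=O)O)[C@@H](c1ccc(O[Si](C(C)C)(C(C)C)C(C)C)c(O[Si](C(C)C)(C(C)C)C(C)C)c1)O2 | intermediate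
13 | sodium (2R)-3-(3,4-dihydroxyphenyl)-2-hydroxypropanoate (sodium danshensu) | [Na+].[O-]C(=O)[C@@H](Cc1ccc(O)c(O)c1)O | starting material
14 | methyl (2R)-3-(3,4-dihydroxyphenyl)-2-hydroxypropanoate | COC(=O)[C@@H](Cc1ccc(O)c(O)c1)O | intermediate
15 | methyl (2R)-3-[3,4-bis(triisopropylsilyloxy)phenyl]-2-hydroxypropanoate | COC(=O)[C@@H](Cc1ccc(O[Si](C(C)C)(C(C)C)C(C)C)c(O[Si](C(C)C)(C(C)C)C(C)C)c1)O | intermediate
16 | acryloyl chloride | C=CC(=O)Cl | starting material
17 | methyl (2R)-2-(acryloyloxy)-3-[3,4-bis(triisopropylsilyloxy)phenyl]propanoate | COC(=O)[C@@H](Cc1ccc(O[Si](C(C)C)(C(C)C)C(C)C)c(O[Si](C(C)C)(C(C)C)C(C)C)c1)OC(=O)C=C | intermediate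
18 | (2S,3S)-2-[3,4-bis(triisopropylsilyloxy)phenyl]-4-[(E)-3-({(2R)-3-[3,4-bis(triisopropylsilyloxy)phenyl]-1-methoxy-1-oxopropan-2-yl}oxy)-3-oxoprop-1-en-1-yl]-7-(triisopropylsilyloxy)-2,3-dihydro-1-benzofuran-3-carboxylic acid | COC(=O)[C@@H](Cc1ccc(O[Si](C(C)C)(C(C)C)C(C)C)c(O[Si](C(C)C)(C(C)C)C(C)C)c1)OC(=O)/C=C/c1ccc(O[Si](C(C)C)(C(C)C)C(C)C)c2c1[C@H](C(=O)O)[C@@H](c1ccc(O[Si](C(C)C)(C(C)C)C(C)C)c(O[Si](C(C)C)(C(C)C)C(C)C)c1)O2 | intermediate
19 | (2S,3S)-2-(3,4-dihydroxyphenyl)-4-[(E)-3-{[(2R)-3-(3,4-dihydroxyphenyl)-1-methoxy-1-oxopropan-2-yl]oxy}-3-oxoprop-1-en-1-yl]-7-hydroxy-2,3-dihydro-1-benzofuran-3-carboxylic acid | COC(=O)[C@@H](Cc1ccc(O)c(O)c1)OC(=O)/C=C/c1ccc(O)c2c1[C@H](C(=O)O)[C@@H](c1ccc(O)c(O)c1)O2 | target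

**Count and risks**
Total steps: 12. Longest linear sequence: 9 steps (steps 1–7, 11, 12 from compound 1); the acrylate half takes 3 steps (8–10) before the union.

Steps most likely to fail:

1. Step 11. The catalyst may die (Pd black) before full conversion, while the elaborate acrylate is consumed by oligomerisation and some aryl silyl ether is lost during prolonged heating with bicarbonate. Fallback, joining the halves through the ester bond instead: from 12, the same directed olefination is run with tert-butyl acrylate, a small olefin usable in large excess, to give (2S,3S)-2-[3,4-bis(triisopropylsilyloxy)phenyl]-4-[(E)-3-tert-butoxy-3-oxoprop-1-enyl]-7-(triisopropylsilyloxy)-2,3-dihydro-1-benzofuran-3-carboxylic acid F1. The C3 acid is masked with allyl bromide/KHCO3 in DMF as the allyl ester F2. TFA/CH2Cl2 at 0 °C removes the tert-butyl group to give the cinnamic acid F3. Steglich esterification (EDC, DMAP, CH2Cl2) with alcohol 15 gives the allyl ester of the coupled product F4. Deallylation with Pd(PPh3)4/morpholine returns the route at 18.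

2. Step 4. Enantiotopic discrimination at the doubly ortho-substituted carbenoid may be insufficient, or the carbene may be diverted to an oxonium ylide at the ether oxygen followed by a [1,2]-shift. Fallback with substrate control added: from 5, saponification (LiOH, THF/H2O) gives the arylacetic acid F5. Steglich esterification with (S)-2-hydroxy-1-(pyrrolidin-1-yl)propan-1-one F6 (from ethyl (S)-lactate and pyrrolidine, neat, heat) gives the lactamide auxiliary ester F7. Diazo transfer (p-ABSA, DBU) gives the diazo ester F8. Insertion catalysed by Rh2(DOSP)4 (matched enantiomer) under combined catalyst and auxiliary control should give the trans auxiliary ester F9, with the matched auxiliary/catalyst pairing to be confirmed. Treatment as in step 5 (NaOMe/MeOH, then LiOH) removes the auxiliary through methyl ester 8 and returns the route at 9.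

3. Step 2. The 2-phenoxide may lactonise onto the neighbouring ester, the resulting benzofuranone enolate would then be C-alkylated, and etherification of the flanked 2-OH may be incomplete. Fallback without a free phenoxide: from 3, double Mitsunobu etherification with commercial 3,4-bis(benzyloxy)benzyl alcohol (PPh3, DIAD, THF, 0 °C to rt) returns the route at 5; no new compound is made (F0).

Further compounds
F1 | step 11 | (2S,3S)-2-[3,4-bis(triisopropylsilyloxy)phenyl]-4-[(E)-3-tert-butoxy-3-oxoprop-1-enyl]-7-(triisopropylsilyloxy)-2,3-dihydro-1-benzofuran-3-carboxylic acid | CC(C)(C)OC(=O)/C=C/c1ccc(O[Si](C(C)C)(C(C)C)C(C)C)c2c1[C@H](C(=O)O)[C@@H](c1ccc(O[Si](C(C)C)(C(C)C)C(C)C)c(O[Si](C(C)C)(C(C)C)C(C)C)c1)O2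
F2 | step 11 | allyl (2S,3S)-2-[3,4-bis(triisopropylsilyloxy)phenyl]-4-[(E)-3-tert-butoxy-3-oxoprop-1-enyl]-7-(triisopropylsilyloxy)-2,3-dihydro-1-benzofuran-3-carboxylate | CC(C)(C)OC(=O)/C=C/c1ccc(O[Si](C(C)C)(C(C)C)C(C)C)c2c1[C@H](C(=O)OCC=C)[C@@H](c1ccc(O[Si](C(C)C)(C(C)C)C(C)C)c(O[Si](C(C)C)(C(C)C)C(C)C)c1)O2
F3 | step 11 | (E)-3-{(2S,3S)-3-(allyloxycarbonyl)-2-[3,4-bis(triisopropylsilyloxy)phenyl]-7-(triisopropylsilyloxy)-2,3-dihydro-1-benzofuran-4-yl}acrylic acid | OC(=O)/C=C/c1ccc(O[Si](C(C)C)(C(C)C)C(C)C)c2c1[C@H](C(=O)OCC=C)[C@@H](c1ccc(O[Si](C(C)C)(C(C)C)C(C)C)c(O[Si](C(C)C)(C(C)C)C(C)C)c1)O2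
F4 | step 11 | allyl ester of 18 | COC(=O)[C@@H](Cc1ccc(O[Si](C(C)C)(C(C)C)C(C)C)c(O[Si](C(C)C)(C(C)C)C(C)C)c1)OC(=O)/C=C/c1ccc(O[Si](C(C)C)(C(C)C)C(C)C)c2c1[C@H](C(=O)OCC=C)[C@@H](c1ccc(O[Si](C(C)C)(C(C)C)C(C)C)c(O[Si](C(C)C)(C(C)C)C(C)C)c1)O2
F5 | step 4 | 2-(2,3-bis{[3,4-bis(benzyloxy)benzyl]oxy}phenyl)acetic acid | OC(=O)Cc1cccc(OCc2ccc(OCc3ccccc3)c(OCc3ccccc3)c2)c1OCc1ccc(OCc2ccccc2)c(OCc2ccccc2)c1
F6 | step 4 | (S)-2-hydroxy-1-(pyrrolidin-1-yl)propan-1-one | C[C@H](O)C(=O)N1CCCC1
F7 | step 4 | (S)-1-oxo-1-(pyrrolidin-1-yl)propan-2-yl 2-(2,3-bis{[3,4-bis(benzyloxy)benzyl]oxy}phenyl)acetate | C[C@H](OC(=O)Cc1cccc(OCc2ccc(OCc3ccccc3)c(OCc3ccccc3)c2)c1OCc1ccc(OCc2ccccc2)c(OCc2ccccc2)c1)C(=O)N1CCCC1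
F8 | step 4 | (S)-1-oxo-1-(pyrrolidin-1-yl)propan-2-yl 2-(2,3-bis{[3,4-bis(benzyloxy)benzyl]oxy}phenyl)-2-diazoacetate | C[C@H](OC(=O)C(=[N+]=[N-])c1cccc(OCc2ccc(OCc3ccccc3)c(OCc3ccccc3)c2)c1OCc1ccc(OCc2ccccc2)c(OCc2ccccc2)c1)C(=O)N1CCCC1
F9 | step 4 | (S)-1-oxo-1-(pyrrolidin-1-yl)propan-2-yl (2S,3S)-2-[3,4-bis(benzyloxy)phenyl]-7-{[3,4-bis(benzyloxy)benzyl]oxy}-2,3-dihydro-1-benzofuran-3-carboxylate | c1ccc(OCc3ccc(OCc4ccccc4)c(OCc4ccccc4)c3)c2c1[C@H](C(=O)O[C@@H](C)C(=O)N1CCCC1)[C@@H](c1ccc(OCc3ccccc3)c(OCc3ccccc3)c1)O2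
F0 | step 2 | none | none
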